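**Plan**

1. Miyabenol A is read as two copies of one (2R,3R)-3-aryl-2-(4-hydroxyphenyl)-2,3-dihydrobenzofuran (ring A with its ring B substituent; ring C with the terminal resorcinol ring). They are joined through the central (2S,3S)-dihydrofuran fused to ring B, and ring A carries an E-4-hydroxystyryl arm at C-4.
2. Cuts: (a) the ring A C-4–vinyl bond; (b) in the central dihydrofuran C-3–ring C, C-3–C-2 and C-2–O-1; (c) the same three bonds in the outer dihydrofuran, which is one and the same bromide for both halves.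
3. Enabling feature: in each dihydrofuran O-1/C-7a/C-3a/C-3 (a resorcinol oxygen, two adjacent carbons of ring A, B or C, and the benzylic CH) form a latent o-quinone methide, set free from an O-Boc salicylaldehyde and an aryl anion. C-2 carries only H and a 4-oxyphenyl group, so it is the carbon of a benzyl sulfonium ylide. Each ring is therefore one (4+1) event.
4. Forward: the outer ring is made first (O-Boc bromosalicylaldehyde + 3,5-dimethoxyphenyllithium + ylide → bromide 17). Compound 17 is used twice: as aryllithium (ring C half) and, after formylation, ortho-demethylation and O-Boc formation on ring B, as aldehyde 20 (ring A/B half). Their union with a third ylide closes the central ring last; then demethylation, acetylation, Heck arylation and deacetylation follow.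
5. Stereochemistry: reagent control by the C2-symmetric 2,5-dimethylthiolane of the ylide, (2R,5R) for the outer ring and (2S,5S) for the central ring; 2,3-trans from anti addition and invertive closure; E-alkene from the Heck step.

Key step: step 13

Assumption: the thiolane-derived benzylides are taken to react in the (4+1) annulation through the ylide face predicted by the usual model (aryl syn to the sulfur lone pair, attack past the ring hydrogen and not the ring methyl). On that model the (2R,5R)-sulfide gives 2R,3R rings and the (2S,5S)-sulfide a 2S,3S ring.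

**Route**

Step 1
Reactants: 1 (2S,5S)-hexane-2,5-diol
Product: 2 (2S,5S)-hexane-2,5-diyl dimethanesulfonate
Conditions: MsCl, Et3N, CH2Cl2, 0 °C
Reagents that add atoms: methanesulfonyl chloride, CS(=O)(=O)Cl
Why: Standard O-sulfonylation of both secondary alcohols; the C–O bonds are not touched, so both stereocentres are retained.

Step 2
Reactants: 2 (2S,5S)-hexane-2,5-diyl dimethanesulfonate
Product: 3 (2R,5R)-2,5-dimethylthiolane
Conditions: Na2S·9H2O, DMSO, 25 °C; distillation
Reagents that add atoms: sodium sulfide, [Na+].[Na+].[S-2]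
Why: Double SN2 displacement by sulfide closes the thiolane with inversion at both carbons, which sets the 2R,5R configuration.

Step 3
Reactants: 3 (2R,5R)-2,5-dimethylthiolane; 4 (4-methoxyphenyl)methanol
Product: 5 (2R,5R)-1-[(4-methoxyphenyl)methyl]-2,5-dimethylthiolan-1-ium tetrafluoroborate
Conditions: HBF4·OEt2, CH2Cl2, 0 → 25 °C
Reagents that add atoms: tetrafluoroboric acid, [H+].F[B-](F)(F)F
Why: Acid ionises the 4-methoxybenzyl alcohol and the sulfide captures the cation (S-alkylation to a sulfonium salt); the C2 symmetry makes both sulfur lone pairs equivalent, so one salt should form.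

Step 4
Reactants: 6 (2R,5R)-hexane-2,5-diol
Product: 7 (2R,5R)-hexane-2,5-diyl dimethanesulfonate
Conditions: MsCl, Et3N, CH2Cl2, 0 °C
Reagents that add atoms: methanesulfonyl chloride, CS(=O)(=O)Cl
Why: As step 1, in the enantiomeric series.

Step 5
Reactants: 7 (2R,5R)-hexane-2,5-diyl dimethanesulfonate
Product: 8 (2S,5S)-2,5-dimethylthiolane
Conditions: Na2S·9H2O, DMSO, 25 °C; distillation
Reagents that add atoms: sodium sulfide, [Na+].[Na+].[S-2]
Why: As step 2; double SN2 inversion gives the 2S,5S sulfide.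

Step 6
Reactants: 8 (2S,5S)-2,5-dimethylthiolane; 4 (4-methoxyphenyl)methanol
Product: 9 (2S,5S)-1-[(4-methoxyphenyl)methyl]-2,5-dimethylthiolan-1-ium tetrafluoroborate
Conditions: HBF4·OEt2, CH2Cl2, 0 → 25 °C
Reagents that add atoms: tetrafluoroboric acid, [H+].F[B-](F)(F)F
Why: As step 3, in the enantiomeric series.

Step 7
Reactants: 10 2-bromo-4,6-dimethoxybenzaldehyde
Product: 11 2-bromo-6-hydroxy-4-methoxybenzaldehyde
Conditions: BCl3, CH2Cl2, −78 → 0 °C; aqueous work-up
Reagents that add atoms: none
Why: Chelation-controlled demethylation: BCl3 bound to the formyl oxygen cleaves only the ortho methyl ether and leaves the para one.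

Step 8
Reactants: 11 2-bromo-6-hydroxy-4-methoxybenzaldehyde
Product: 12 tert-butyl 3-bromo-2-formyl-5-methoxyphenyl carbonate
Conditions: Boc2O, i-Pr2NEt, DMAP (cat.), THF, 0 → 25 °C
Reagents that add atoms: di-tert-butyl dicarbonate, CC(C)(C)OC(=O)OC(=O)OC(C)(C)C
Why: DMAP-catalysed O-acylation of the phenol gives the aryl tert-butyl carbonate that later acts as the internal leaving group.

Step 9
Reactants: 13 1-bromo-3,5-dimethoxybenzene; 12 tert-butyl 3-bromo-2-formyl-5-methoxyphenyl carbonate; 5 (2R,5R)-1-[(4-methoxyphenyl)methyl]-2,5-dimethylthiolan-1-ium tetrafluoroborate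
Product: 17 (2R,3R)-4-bromo-3-(3,5-dimethoxyphenyl)-6-methoxy-2-(4-methoxyphenyl)-2,3-dihydro-1-benzofuran, via aryllithium 14 (not isolated), via sulfonium ylide 15 (not isolated), via o-quinone methide 16 (not isolated)
Conditions: n-BuLi, THF, −78 °C; 12, −78 °C; then 5 + LiN(SiMe3)2 (premixed, THF, −78 °C), MgBr2·OEt2, −78 → −20 °C
Reagents that add atoms: none
Why: Proposed new method: aryllithium 14 adds to the aldehyde of 12, O-to-O Boc transfer and magnesium-assisted loss of tert-butyl carbonate give o-quinone methide 16, which benzylide 15 traps by conjugate addition and 5-exo-tet closure with loss of the thiolane; the closest known reaction types are the O-Boc salicylaldehyde/organometal route to o-quinone methides and their (4+1) annulation with sulfonium ylides; C-2 (R) is set by the ylide face fixed by the (2R,5R)-thiolane and C-3 (R) by the trans-leading anti addition.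

Step 10
Reactants: 17 (2R,3R)-4-bromo-3-(3,5-dimethoxyphenyl)-6-methoxy-2-(4-methoxyphenyl)-2,3-dihydro-1-benzofuran
Product: 18 2-[(2R,3R)-4-bromo-6-methoxy-2-(4-methoxyphenyl)-2,3-dihydro-1-benzofuran-3-yl]-4,6-dimethoxybenzaldehyde
Conditions: POCl3, DMF, 0 → 60 °C; then H2O
Reagents that add atoms: N,N-dimethylformamide (formyl carbon), CN(C)C=O; water (formyl oxygen), O
Why: Vilsmeier–Haack formylation: the chloroiminium ion should attack the most electron-rich ring (the 3,5-dimethoxyphenyl group; ring A is damped by bromine, the anisyl ring has one donor) para to one methoxy group and ortho to the other, the usual site in 5-alkylresorcinol dimethyl ethers; the two such positions are equivalent by rotation and no stereocentre is touched.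

Step 11
Reactants: 18 2-[(2R,3R)-4-bromo-6-methoxy-2-(4-methoxyphenyl)-2,3-dihydro-1-benzofuran-3-yl]-4,6-dimethoxybenzaldehyde
Product: 19 2-[(2R,3R)-4-bromo-6-methoxy-2-(4-methoxyphenyl)-2,3-dihydro-1-benzofuran-3-yl]-6-hydroxy-4-methoxybenzaldehyde
Conditions: BCl3, CH2Cl2, −78 → −20 °C; aqueous work-up
Reagents that add atoms: none
Why: The same chelation-controlled demethylation as in step 7; only the methoxy group ortho to the new formyl group is activated, and any reversible opening of the dihydrofuran can only return the favoured trans ring.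

Step 12
Reactants: 19 2-[(2R,3R)-4-bromo-6-methoxy-2-(4-methoxyphenyl)-2,3-dihydro-1-benzofuran-3-yl]-6-hydroxy-4-methoxybenzaldehyde
Product: 20 tert-butyl 3-[(2R,3R)-4-bromo-6-methoxy-2-(4-methoxyphenyl)-2,3-dihydro-1-benzofuran-3-yl]-2-formyl-5-methoxyphenyl carbonate
Conditions: Boc2O, i-Pr2NEt, DMAP (cat.), THF, 0 → 25 °C
Reagents that add atoms: di-tert-butyl dicarbonate, CC(C)(C)OC(=O)OC(=O)OC(C)(C)C
Why: DMAP-catalysed carbonate formation at the only free phenol, as in step 8.

Step 13
Reactants: 17 (2R,3R)-4-bromo-3-(3,5-dimethoxyphenyl)-6-methoxy-2-(4-methoxyphenyl)-2,3-dihydro-1-benzofuran; 20 tert-butyl 3-[(2R,3R)-4-bromo-6-methoxy-2-(4-methoxyphenyl)-2,3-dihydro-1-benzofuran-3-yl]-2-formyl-5-methoxyphenyl carbonate; 9 (2S,5S)-1-[(4-methoxyphenyl)methyl]-2,5-dimethylthiolan-1-ium tetrafluoroborate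
Product: 24 (2R,3R)-4-bromo-6-methoxy-2-(4-methoxyphenyl)-3-{(2S,3S)-6-methoxy-2-(4-methoxyphenyl)-3-[(2R,3R)-3-(3,5-dimethoxyphenyl)-6-methoxy-2-(4-methoxyphenyl)-2,3-dihydro-1-benzofuran-4-yl]-2,3-dihydro-1-benzofuran-4-yl}-2,3-dihydro-1-benzofuran, via aryllithium 21 (not isolated), via sulfonium ylide 22 (not isolated), via o-quinone methide 23 (not isolated)
Conditions: n-BuLi, THF, −78 °C; 20, −78 °C; then 9 + LiN(SiMe3)2 (premixed, THF, −78 °C), MgBr2·OEt2, −78 → −20 °C
Reagents that add atoms: none
Why: Proposed new method: aryllithium 21 adds to the formyl group of 20, the alkoxide takes over the Boc group from the neighbouring phenol oxygen, and magnesium-assisted 1,4-elimination of tert-butyl carbonate unveils o-quinone methide 23, whose exocyclic carbon (future C-3) is attacked by benzylide 22 in an aromatisation-driven conjugate addition before the ring B phenoxide displaces the thiolane from the benzylic carbon (future C-2). The closest known reaction types are the generation of o-quinone methides from O-Boc salicylaldehydes and organometallic reagents and the (4+1) annulation of o-quinone methides with sulfonium ylides to trans-2,3-dihydrobenzofurans; new are their one-flask merger, the semistabilised chiral benzylide and the use of the cascade to join two advanced fragments. The central dihydrofuran closes in a formal (4+1) mode: Michael-type addition forms C-3–C-2, then a 5-exo-tet O-alkylation forms O-1–C-2. The (2S,5S)-thiolane fixes the reacting face of the ylide carbon (aryl syn to the sulfur lone pair, one flank screened by a ring methyl) and the anti approach to the quinone methide then sets C-3 as S; C-2 emerges S by invertive closure and would be returned to the same trans arrangement even if closure gained SN1 character through the 4-methoxyphenyl group. The step needs chemoselectivity (21 must add to the formyl group and neither attack the carbonate nor exchange with the ring A bromide, which the low temperature, the 1:1 stoichiometry and the higher electrophilicity of the aldehyde should secure) and facial selectivity on a quinone methide flanked by two resident dihydrobenzofurans, where the reagent-controlled ylide is meant to override any substrate bias. The ring A bromide and the eight methyl ethers are spectators.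

Step 14
Reactants: 24 bromo octamethyl ether (product of step 13)
Product: 25 (2R,3R)-4-bromo-3-{(2S,3S)-3-[(2R,3R)-3-(3,5-dihydroxyphenyl)-6-hydroxy-2-(4-hydroxyphenyl)-2,3-dihydro-1-benzofuran-4-yl]-6-hydroxy-2-(4-hydroxyphenyl)-2,3-dihydro-1-benzofuran-4-yl}-2-(4-hydroxyphenyl)-2,3-dihydro-1-benzofuran-6-ol
Conditions: BBr3 (excess), CH2Cl2, −78 → 0 °C; then MeOH/H2O
Reagents that add atoms: none
Why: Lewis-acid cleavage of the eight aryl methyl ethers while no alkene is present; reversible C-2–O ionisation of the 2-aryl dihydrofurans can only return the favoured 2,3-trans rings and C-3 is not affected.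

Step 15
Reactants: 25 bromo octaphenol
Product: 26 octaacetate of 25
Conditions: Ac2O, pyridine, DMAP (cat.), 25 °C
Reagents that add atoms: acetic anhydride, CC(=O)OC(C)=O
Why: Exhaustive O-acetylation gives a chromatographable, oxidation-stable substrate whose protecting groups come off under mild non-acidic conditions once the stilbene is in place.

Step 16
Reactants: 26 octaacetate of 25; 27 4-ethenylphenyl acetate
Product: 28 miyabenol A nonaacetate
Conditions: Pd[P(t-Bu)3]2 (cat.), Cy2NMe, 1,4-dioxane, 80 °C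
Reagents that add atoms: none
Why: Mizoroki–Heck reaction: oxidative addition of the hindered aryl bromide to zerovalent palladium carrying P(t-Bu)3, syn insertion of the styrene and syn β-hydride elimination should give the E-stilbene, and the tertiary amine leaves the aryl acetates intact.

Step 17
Reactants: 28 miyabenol A nonaacetate
Product: 29 miyabenol A
Conditions: n-BuNH2, THF (degassed, argon), 0 → 25 °C; dilute aqueous acid work-up
Reagents that add atoms: none
Why: Aminolysis of the nine aryl acetates (active esters) by a primary amine under non-acidic, oxygen-free conditions should release the phenols without touching the stilbene or the benzylic ethers.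

**Compound list**

1 | (2S,5S)-hexane-2,5-diol | C[C@H](O)CC[C@H](C)O | starting material
2 | (2S,5S)-hexane-2,5-diyl dimethanesulfonate | C[C@H](OS(C)(=O)=O)CC[C@H](C)OS(C)(=O)=O | intermediate
3 | (2R,5R)-2,5-dimethylthiolane | C[C@@H]1CC[C@@H](C)S1 | intermediate
4 | (4-methoxyphenyl)methanol | COc1ccc(CO)cc1 | starting material
5 | (2R,5R)-1-[(4-methoxyphenyl)methyl]-2,5-dimethylthiolan-1-ium tetrafluoroborate | C[C@@H]1CC[C@@H](C)[S+]1Cc1ccc(OC)cc1.F[B-](F)(F)F | intermediate
6 | (2R,5R)-hexane-2,5-diol | C[C@@H](O)CC[C@@H](C)O | starting material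
7 | (2R,5R)-hexane-2,5-diyl dimethanesulfonate | C[C@@H](OS(C)(=O)=O)CC[C@@H](C)OS(C)(=O)=O | intermediate
8 | (2S,5S)-2,5-dimethylthiolane | C[C@H]1CC[C@H](C)S1 | intermediate
9 | (2S,5S)-1-[(4-methoxyphenyl)methyl]-2,5-dimethylthiolan-1-ium tetrafluoroborate | C[C@H]1CC[C@H](C)[S+]1Cc1ccc(OC)cc1.F[B-](F)(F)F | intermediate
10 | 2-bromo-4,6-dimethoxybenzaldehyde | COc1cc(OC)c(C=O)c(Br)c1 | starting material
11 | 2-bromo-6-hydroxy-4-methoxybenzaldehyde | COc1cc(O)c(C=O)c(Br)c1 | intermediate
12 | tert-butyl 3-bromo-2-formyl-5-methoxyphenyl carbonate | COc1cc(OC(=O)OC(C)(C)C)c(C=O)c(Br)c1 | intermediate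
13 | 1-bromo-3,5-dimethoxybenzene | COc1cc(Br)cc(OC)c1 | starting material
14 | (3,5-dimethoxyphenyl)lithium | [Li]c1cc(OC)cc(OC)c1 | intermediate (not isolated)
15 | sulfonium ylide of 5: [(2R,5R)-2,5-dimethylthiolan-1-ium-1-yl](4-methoxyphenyl)methanide | C[C@@H]1CC[C@@H](C)[S+]1[CH-]c1ccc(OC)cc1 | intermediate (not isolated)
16 | 5-bromo-6-[(3,5-dimethoxyphenyl)methylidene]-3-methoxycyclohexa-2,4-dien-1-one | O=C1C=C(OC)C=C(Br)C1=Cc1cc(OC)cc(OC)c1 | intermediate (not isolated)
17 | (2R,3R)-4-bromo-3-(3,5-dimethoxyphenyl)-6-methoxy-2-(4-methoxyphenyl)-2,3-dihydro-1-benzofuran | Brc1cc(OC)cc2c1[C@@H](c1cc(OC)cc(OC)c1)[C@H](c1ccc(OC)cc1)O2 | intermediate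
18 | 2-[(2R,3R)-4-bromo-6-methoxy-2-(4-methoxyphenyl)-2,3-dihydro-1-benzofuran-3-yl]-4,6-dimethoxybenzaldehyde | Brc1cc(OC)cc2c1[C@@H](c1cc(OC)cc(OC)c1C=O)[C@H](c1ccc(OC)cc1)O2 | intermediate
19 | 2-[(2R,3R)-4-bromo-6-methoxy-2-(4-methoxyphenyl)-2,3-dihydro-1-benzofuran-3-yl]-6-hydroxy-4-methoxybenzaldehyde | Brc1cc(OC)cc2c1[C@@H](c1cc(OC)cc(O)c1C=O)[C@H](c1ccc(OC)cc1)O2 | intermediate
20 | tert-butyl 3-[(2R,3R)-4-bromo-6-methoxy-2-(4-methoxyphenyl)-2,3-dihydro-1-benzofuran-3-yl]-2-formyl-5-methoxyphenyl carbonate | Brc1cc(OC)cc2c1[C@@H](c1cc(OC)cc(OC(=O)OC(C)(C)C)c1C=O)[C@H](c1ccc(OC)cc1)O2 | intermediate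
21 | [(2R,3R)-3-(3,5-dimethoxyphenyl)-6-methoxy-2-(4-methoxyphenyl)-2,3-dihydro-1-benzofuran-4-yl]lithium | [Li]c1cc(OC)cc2c1[C@@H](c1cc(OC)cc(OC)c1)[C@H](c1ccc(OC)cc1)O2 | intermediate (not isolated)
22 | sulfonium ylide of 9: [(2S,5S)-2,5-dimethylthiolan-1-ium-1-yl](4-methoxyphenyl)methanide | C[C@H]1CC[C@H](C)[S+]1[CH-]c1ccc(OC)cc1 | intermediate (not isolated)
23 | ring B o-quinone methide: 5-[(2R,3R)-4-bromo-6-methoxy-2-(4-methoxyphenyl)-2,3-dihydro-1-benzofuran-3-yl]-6-{[(2R,3R)-3-(3,5-dimethoxyphenyl)-6-methoxy-2-(4-methoxyphenyl)-2,3-dihydro-1-benzofuran-4-yl]methylidene}-3-methoxycyclohexa-2,4-dien-1-one | Brc1cc(OC)cc2c1[C@@H](C1=CC(OC)=CC(=O)C1=Cc1cc(OC)cc3c1[C@@H](c1cc(OC)cc(OC)c1)[C@H](c1ccc(OC)cc1)O3)[C@H](c1ccc(OC)cc1)O2 | intermediate (not isolated)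
24 | bromo octamethyl ether: (2R,3R)-4-bromo-6-methoxy-2-(4-methoxyphenyl)-3-{(2S,3S)-6-methoxy-2-(4-methoxyphenyl)-3-[(2R,3R)-3-(3,5-dimethoxyphenyl)-6-methoxy-2-(4-methoxyphenyl)-2,3-dihydro-1-benzofuran-4-yl]-2,3-dihydro-1-benzofuran-4-yl}-2,3-dihydro-1-benzofuran | Brc1cc(OC)cc2c1[C@@H](c1cc(OC)cc3c1[C@H](c1cc(OC)cc4c1[C@@H](c1cc(OC)cc(OC)c1)[C@H](c1ccc(OC)cc1)O4)[C@@H](c1ccc(OC)cc1)O3)[C@H](c1ccc(OC)cc1)O2 | intermediate
25 | bromo octaphenol: 24 with all eight methoxy groups replaced by hydroxy groups | Brc1cc(O)cc2c1[C@@H](c1cc(O)cc3c1[C@H](c1cc(O)cc4c1[C@@H](c1cc(O)cc(O)c1)[C@H](c1ccc(O)cc1)O4)[C@@H](c1ccc(O)cc1)O3)[C@H](c1ccc(O)cc1)O2 | intermediate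
26 | octaacetate of 25 (all eight phenols as acetates) | Brc1cc(OC(C)=O)cc2c1[C@@H](c1cc(OC(C)=O)cc3c1[C@H](c1cc(OC(C)=O)cc4c1[C@@H](c1cc(OC(C)=O)cc(OC(C)=O)c1)[C@H](c1ccc(OC(C)=O)cc1)O4)[C@@H](c1ccc(OC(C)=O)cc1)O3)[C@H](c1ccc(OC(C)=O)cc1)O2 | intermediate
27 | 4-ethenylphenyl acetate (4-acetoxystyrene) | CC(=O)Oc1ccc(C=C)cc1 | starting material
28 | miyabenol A nonaacetate | CC(=O)Oc1ccc(/C=C/c2cc(OC(C)=O)cc3c2[C@@H](c2cc(OC(C)=O)cc4c2[C@H](c2cc(OC(C)=O)cc5c2[C@@H](c2cc(OC(C)=O)cc(OC(C)=O)c2)[C@H](c2ccc(OC(C)=O)cc2)O5)[C@@H](c2ccc(OC(C)=O)cc2)O4)[C@H](c2ccc(OC(C)=O)cc2)O3)cc1 | intermediate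
29 | miyabenol A | Oc1ccc(/C=C/c2cc(O)cc3c2[C@@H](c2cc(O)cc4c2[C@H](c2cc(O)cc5c2[C@@H](c2cc(O)cc(O)c2)[C@H](c2ccc(O)cc2)O5)[C@@H](c2ccc(O)cc2)O4)[C@H](c2ccc(O)cc2)O3)cc1 | target

**Totals**

Total step count: 17.
Longest linear sequence: 12 steps (steps 1, 2, 3, then 9 to 17); counted from aldehyde 10 it is 11 steps (steps 7 to 17).

**Steps most likely to fail**

1. Step 13. The three events of the cascade may fall out of step. The hindered aldehyde may add the aryllithium slowly, so that the ylide meets unreacted aldehyde or decays before the quinone methide is released. Conjugate addition at the doubly flanked exocyclic carbon may be slower than loss of the quinone methide to tert-butoxide or oligomerisation. Facial selectivity may be eroded by a mismatched substrate bias. The fallback uses known chemistry and separates fragment union from ring closure; it sets out from 19 and 17. Compound 19 is deprotonated with NaH in THF to the sodium phenolate F1. Aryllithium 21 (from 17 and n-BuLi) is added at −78 °C and gives, after work-up, the o-hydroxybenzhydrol F2 as a mixture at the carbinol carbon. 4-MeC6H4SO2H in CH2Cl2 converts it into the 2-(sulfonylmethyl)phenol F3 through acid-catalysed substitution. F3, salt 9 and Cs2CO3 in MeCN at 0 → 25 °C then release quinone methide 23 slowly in the presence of ylide 22 (the established two-component (4+1) annulation) and return to the route at 24.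

2. Step 9. Over-addition of a second aryllithium to the quinone methide, or attack of the ylide or the amide base on the carbonate before the Boc group has migrated, may divert material; the anti/syn topicity of the ylide addition may be low. The fallback uses the same known two-component annulation and sets out from 11 and 13. Compound 11 is deprotonated with NaH to the sodium phenolate F4. Aryllithium 14 (from 13) adds to give the o-hydroxybenzhydrol F5. 4-MeC6H4SO2H gives the sulfone F6. F6, salt 5 and Cs2CO3 in MeCN then give, through 16 and 15, bromide 17, where the route is rejoined.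

3. Step 10. Positional selectivity of the electrophilic attack may be poor (the position between the two methoxy groups of the dimethoxyphenyl ring, or C-5/C-7 of ring A, instead of the position next to the benzylic carbon), and the acidic medium may open the dihydrofuran. The fallback carries the ring B formyl carbon and a differentiated oxygen from the start; it sets out from 11 and returns at 19. Compound 11 with MOMCl and i-Pr2NEt gives the methoxymethyl ether F7. Me3SiOCH2CH2OSiMe3 with catalytic Me3SiOTf at −78 °C gives the dioxolane F8. Bromine–lithium exchange with n-BuLi gives the aryllithium F9. F9 is combined with 12 and then ylide 15/MgBr2·OEt2 exactly as in step 9 and gives, through the o-quinone methide F10, the acetal-protected dihydrobenzofuran F11. Aqueous HCl in THF then removes the dioxolane and the methoxymethyl group in one operation to give 19. Bromide 17 is still made by step 9 for use as the aryllithium partner.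

**Further compounds**

F1 | step 13 | sodium 3-[(2R,3R)-4-bromo-6-methoxy-2-(4-methoxyphenyl)-2,3-dihydro-1-benzofuran-3-yl]-2-formyl-5-methoxyphenolate | Brc1cc(OC)cc2c1[C@@H](c1cc(OC)cc([O-])c1C=O)[C@H](c1ccc(OC)cc1)O2.[Na+]
F2 | step 13 | 3-[(2R,3R)-4-bromo-6-methoxy-2-(4-methoxyphenyl)-2,3-dihydro-1-benzofuran-3-yl]-2-{[(2R,3R)-3-(3,5-dimethoxyphenyl)-6-methoxy-2-(4-methoxyphenyl)-2,3-dihydro-1-benzofuran-4-yl](hydroxy)methyl}-5-methoxyphenol (mixture at the carbinol carbon) | Brc1cc(OC)cc2c1[C@@H](c1cc(OC)cc(O)c1C(O)c1cc(OC)cc3c1[C@@H](c1cc(OC)cc(OC)c1)[C@H](c1ccc(OC)cc1)O3)[C@H](c1ccc(OC)cc1)O2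
F3 | step 13 | 3-[(2R,3R)-4-bromo-6-methoxy-2-(4-methoxyphenyl)-2,3-dihydro-1-benzofuran-3-yl]-2-{[(2R,3R)-3-(3,5-dimethoxyphenyl)-6-methoxy-2-(4-methoxyphenyl)-2,3-dihydro-1-benzofuran-4-yl](4-methylbenzenesulfonyl)methyl}-5-methoxyphenol (mixture at the sulfonyl-bearing carbon) | Brc1cc(OC)cc2c1[C@@H](c1cc(OC)cc(O)c1C(c1cc(OC)cc3c1[C@@H](c1cc(OC)cc(OC)c1)[C@H](c1ccc(OC)cc1)O3)S(=O)(=O)c1ccc(C)cc1)[C@H](c1ccc(OC)cc1)O2
F4 | step 9 | sodium 3-bromo-2-formyl-5-methoxyphenolate | COc1cc([O-])c(C=O)c(Br)c1.[Na+]
F5 | step 9 | 3-bromo-2-[(3,5-dimethoxyphenyl)(hydroxy)methyl]-5-methoxyphenol (racemic) | COc1cc(O)c(C(O)c2cc(OC)cc(OC)c2)c(Br)c1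
F6 | step 9 | 3-bromo-2-[(3,5-dimethoxyphenyl)(4-methylbenzenesulfonyl)methyl]-5-methoxyphenol (racemic) | COc1cc(O)c(C(c2cc(OC)cc(OC)c2)S(=O)(=O)c2ccc(C)cc2)c(Br)c1
F7 | step 10 | 2-bromo-4-methoxy-6-(methoxymethoxy)benzaldehyde | COCOc1cc(OC)cc(Br)c1C=O
F8 | step 10 | 2-[2-bromo-4-methoxy-6-(methoxymethoxy)phenyl]-1,3-dioxolane | COCOc1cc(OC)cc(Br)c1C1OCCO1
F9 | step 10 | [2-(1,3-dioxolan-2-yl)-5-methoxy-3-(methoxymethoxy)phenyl]lithium | [Li]c1cc(OC)cc(OCOC)c1C1OCCO1
F10 | step 10 | 5-bromo-6-{[2-(1,3-dioxolan-2-yl)-5-methoxy-3-(methoxymethoxy)phenyl]methylidene}-3-methoxycyclohexa-2,4-dien-1-one | O=C1C=C(OC)C=C(Br)C1=Cc1cc(OC)cc(OCOC)c1C1OCCO1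
F11 | step 10 | (2R,3R)-4-bromo-3-[2-(1,3-dioxolan-2-yl)-5-methoxy-3-(methoxymethoxy)phenyl]-6-methoxy-2-(4-methoxyphenyl)-2,3-dihydro-1-benzofuran | Brc1cc(OC)cc2c1[C@@H](c1cc(OC)cc(OCOC)c1C1OCCO1)[C@H](c1ccc(OC)cc1)O2
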